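## Retrosynthetic overview

1. The target comes from its 14‑O‑silyl ether. The cycloheptenone is formed by a transannular oxy‑Cope shift of an 11‑membered vibsanin‑B‑type dienone: C5–C10 forms, C7–C8 breaks. This one step sets C5, C10 and the E‑enol senecioate.
2. The 11‑membered ring comes from an acyclic seco‑ester. CO is inserted as C4 between a C3 alkenyl iodide and a C5 alkenylstannane. Ring order: the 11‑membered ring first, then contraction to the 7‑membered ring in the same operation.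
3. The seco‑ester comes from SN2 opening at C8 of a Sharpless‑derived (7S,8S)‑epoxide with senecioic acid. C3 and C18 are added by an iodo‑Wittig reaction and i‑Bu2AlH reduction.
4. The quaternary C11 and the E‑C9=C10 alkene come from a Johnson–Claisen rearrangement with 1,3‑chirality transfer from a C9 carbinol.
5. The C9–C10 bond comes from a (Z)‑alkenyllithium (carbocupration, Shi epoxidation for C14) and an epoxy aldehyde.

Assumption: vibsane numbering is used throughout.
- C1 is the ring CH2. C2=C3 is the ring alkene, and C18 is the CH2OH on C3. C4 is the ring C=O.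
- C5 carries the acetonyl group C6–C7(=O)–C19.
- C10 carries C9H=C8H–O‑senecioyl.
- C11 is quaternary, with methyl C20 and the chain C12–C17.
- In this numbering the given SMILES is (5S,10S,11S,14R,8E).

## Route

Step 1
Reactants: 1 5‑bromo‑2‑methylpent‑2‑ene; 2 propyne
Product: 6 (1Z)‑1‑iodo‑2,6‑dimethylhepta‑1,5‑diene, via homoprenyl Grignard reagent 3 (not isolated), via homoprenylcopper 4 (not isolated), via (Z)‑alkenylcopper 5 (not isolated)
Conditions: Mg, Et2O, reflux; CuBr·SMe2, Et2O–Me2S, −45 °C; 2, −25 °C, 3 h; I2, THF, −50 → 0 °C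
Reagents that add atoms: iodine, II; magnesium, [Mg]; CuBr·SMe2, [Cu]Br.CSC (Mg and Cu stay only in 3–5)
Why: In this Normant carbocupration the primary alkylcopper adds syn across propyne with copper on the terminal carbon, so the chain and copper (then iodine, with retention) end up cis, which fixes the (Z)‑C10=C11 geometry.

Step 2
Reactants: 6 (1Z)‑1‑iodo‑2,6‑dimethylhepta‑1,5‑diene
Product: 7 (3R)‑3‑[(3Z)‑4‑iodo‑3‑methylbut‑3‑en‑1‑yl]‑2,2‑dimethyloxirane
Conditions: D‑fructose‑derived Shi ketone (30 mol %), Oxone (2KHSO5·KHSO4·K2SO4), K2CO3, Bu4NHSO4, MeCN–DMM–aq. Na2B4O7/Na2EDTA, 0 °C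
Reagents that add atoms: potassium peroxymonosulfate (active part of Oxone), [K+].[O-]S(=O)(=O)OO
Why: In this Shi asymmetric epoxidation the chiral dioxirane attacks only the electron‑rich C14=C15 alkene (the iodoalkene is deactivated), and its spiro transition state gives the (14R)‑epoxide.

Step 3
Reactants: 7 (3R)‑epoxide
Product: 8 tert‑butyl{[(3R,6Z)‑7‑iodo‑2,6‑dimethylhepta‑1,6‑dien‑3‑yl]oxy}dimethylsilane
Conditions: TBSOTf, 2,6‑lutidine, toluene, −78 → −20 °C
Reagents that add atoms: tert‑butyldimethylsilyl triflate, CC(C)(C)[Si](C)(C)OS(=O)(=O)C(F)(F)F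
Why: In this silyl triflate/amine epoxide‑to‑allyl silyl ether isomerisation the silylated epoxide ionises at the tertiary C15 and loses a methyl proton, so the C14–O bond is never touched and (14R) is kept while the alcohol emerges already protected.

Step 4
Reactants: 9 (2E)‑3‑methylpent‑2‑en‑4‑yn‑1‑ol
Product: 10 (2E,4E)‑3‑methyl‑5‑(tributylstannyl)penta‑2,4‑dien‑1‑ol
Conditions: Bu3SnH, PdCl2(PPh3)2 (2 mol %), THF, 0 °C; the minor internal stannane is removed on Et3N‑washed silica
Reagents that add atoms: tributyltin hydride, CCCC[SnH](CCCC)CCCC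
Why: Palladium‑catalysed syn hydrostannation of the terminal alkyne puts tin on the less hindered carbon and gives the E‑C5=C6 alkenylstannane.

Step 5
Reactants: 10 stannyl dienol
Product: 11 {(2S,3S)‑3‑methyl‑3‑[(E)‑2‑(tributylstannyl)ethenyl]oxiran‑2‑yl}methanol
Conditions: Ti(OiPr)4 (10 mol %), L‑(+)‑DIPT (13 mol %), t‑BuOOH, 4 Å MS, CH2Cl2, −20 °C
Reagents that add atoms: tert‑butyl hydroperoxide, CC(C)(C)OO
Why: The Sharpless asymmetric epoxidation is directed by the C9 hydroxyl to the allylic C7=C8 alkene only, and L‑(+)‑tartrate gives (7S,8S), with the same facial sense as for geraniol.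

Step 6
Reactants: 11 epoxy alcohol
Product: 12 (2R,3S)‑3‑methyl‑3‑[(E)‑2‑(tributylstannyl)ethenyl]oxirane‑2‑carbaldehyde
Conditions: Pr4N[RuO4] (5 mol %), NMO, 4 Å MS, CH2Cl2, 0 °C → rt
Reagents that add atoms: none
Why: The neutral Ley–Griffith oxidation stops at the aldehyde and leaves the acid‑sensitive epoxide, the stannane and both stereocentres untouched (the C8 descriptor changes only by CIP priority).

Step 7
Reactants: 8 (Z)‑alkenyl iodide; 12 epoxy aldehyde
Product: 14 (1S,2Z,6R)‑6‑(tert‑butyldimethylsilyloxy)‑3,7‑dimethyl‑1‑{(2S,3S)‑3‑methyl‑3‑[(E)‑2‑(tributylstannyl)ethenyl]oxiran‑2‑yl}octa‑2,7‑dien‑1‑ol, that is (7S,8S,9S,10Z,14R), via alkenyllithium 13 (not isolated)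
Conditions: t‑BuLi (2.0 equiv), Et2O, −78 °C; 12, −78 °C; H2O
Reagents that add atoms: tert‑butyllithium, [Li]C(C)(C)C (Li stays only in 13)
Why: After I/Li exchange with retention, a Felkin–Anh (Cornforth) 1,2‑addition takes place in which the aldehyde reacts with C=O anti to the epoxide C–O bond and the nucleophile enters past the epoxide oxygen, away from C7 whose methyl is cis to the formyl group, giving the anti (erythro) carbinol (9S).

Step 8
Reactants: 14 epoxy allylic alcohol
Product: 17 ethyl (3S,4E)‑3‑[(3R)‑3‑(tert‑butyldimethylsilyloxy)‑4‑methylpent‑4‑en‑1‑yl]‑3‑methyl‑5‑{(2S,3S)‑3‑methyl‑3‑[(E)‑2‑(tributylstannyl)ethenyl]oxiran‑2‑yl}pent‑4‑enoate, via mixed orthoester 15 (not isolated), via ketene acetal 16 (not isolated)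
Conditions: MeC(OEt)3 (10 equiv), 2‑nitrophenol (5 mol %), xylene, 135 °C, EtOH distilled off
Reagents that add atoms: triethyl orthoacetate, CC(OCC)(OCC)OCC
Why: The Johnson–Claisen [3,3] shift runs through a chair with the oxiranyl group equatorial (the axial alternative clashes with the cis C12 chain), so chirality passes suprafacially from C9–O to the new C11–C1 bond, (9S,10Z) gives (11S) with E‑C9=C10, and the weak phenol catalyst spares stannane and epoxide.

Step 9
Reactants: 18 ethyl (triphenyl‑λ5‑phosphanylidene)acetate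
Product: 19 ethyl iodo(triphenyl‑λ5‑phosphanylidene)acetate
Conditions: NIS, CH2Cl2, −20 °C
Reagents that add atoms: N‑iodosuccinimide, O=C1CCC(=O)N1I
Why: Electrophilic iodination of the stabilised ylide gives the iodophosphonium salt, and the succinimide anion deprotonates it to the isolable iodo‑ylide, so no I+ source reaches the stannane later.

Step 10
Reactants: 17 ethyl ester; 19 iodo‑ylide
Product: 21 ethyl (2Z,5S,6E)‑2‑iodo‑5‑methyl‑hepta‑2,6‑dienoate carrying the C12–C17 chain at C5 of the heptadienoate chain and the stannylvinyl oxirane at its C7, that is (2Z,7S,8S,11S,14R) in vibsane numbering, via aldehyde 20 (not isolated)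
Conditions: i‑Bu2AlH (1.05 equiv), CH2Cl2, −78 °C; 19 (1.5 equiv), −78 → 40 °C; aq. potassium sodium tartrate
Reagents that add atoms: none
Why: Partial ester reduction is followed by a Wittig olefination in the same flask, and the stabilised iodo‑ylide places the ester trans to the chain, so iodine sits cis to C1 (Z), which is the geometry the later C3–C4 bond needs.

Step 11
Reactants: 21 α‑iodoenoate
Product: 22 the corresponding (2Z)‑2‑iodoallylic alcohol (C18–OH)
Conditions: i‑Bu2AlH (2.3 equiv), CH2Cl2, −78 °C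
Reagents that add atoms: none
Why: 1,2‑Reduction of the enoate with i‑Bu2AlH at −78 °C is faster than any attack on the alkenyl iodide, the stannane or the epoxide and leaves all geometry unchanged.

Step 12
Reactants: 22 iodoallylic alcohol epoxide; 23 3‑methylbut‑2‑enoic acid (senecioic acid)
Product: 24 (1E,3S,4R,5E,7S,9Z)‑7‑[(3R)‑3‑(tert‑butyldimethylsilyloxy)‑4‑methylpent‑4‑en‑1‑yl]‑3,11‑dihydroxy‑10‑iodo‑3,7‑dimethyl‑1‑(tributylstannyl)undeca‑1,5,9‑trien‑4‑yl 3‑methylbut‑2‑enoate, that is (7S,8R,11S,14R)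
Conditions: 23 (3 equiv), Cs2CO3 (25 mol %), DMF, 65 °C
Reagents that add atoms: none
Why: Caesium carboxylate opens the epoxide by SN2 attack at the secondary allylic C8 rather than the fully substituted C7, inverting (8S) to (8R), leaving C7–O intact as the free (7S) tertiary alcohol and installing the senecioate without any hydroxyl differentiation.

Step 13
Reactants: 24 seco‑ester
Product: 27 14‑O‑TBS ether of the target, via macrocyclic dienone 25 (not isolated), via enol 26 (not isolated)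
Conditions: Pd2(dba)3 (10 mol %), AsPh3 (40 mol %), CO (1 atm), 1,4‑dioxane (1 mM, syringe pump), 50 °C; filtration through thiol‑functionalised silica under Ar; filtrate 100 °C, 6 h
Reagents that add atoms: carbon monoxide, [C-]#[O+]
Why: Proposed new method: oxidative addition of zerovalent palladium into C3–I, CO insertion, tin‑to‑palladium transfer of the C5 alkenyl group and reductive elimination join C3–C4(=O)–C5 into the 11‑membered dienone 25 with both alkene geometries retained (closest known type: carbonylative Stille coupling of alkenyl iodides with alkenylstannanes to divinyl ketones, also used for macrocyclisation), and on heating 25 undergoes the thermal [3,3] oxy‑Cope shift of 3‑hydroxy‑1,5‑dienes through a chair with the C8 acyloxy group and the C19 methyl equatorial and only OH axial, so (8R) is relayed suprafacially to (10S), the E,E‑diene gives the trans partner (5S), the enol ester comes out E, and enol 26 tautomerises to the methyl ketone.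

Step 14
Reactants: 27 silyl ether
Product: 28 CNP0257974.1 (target)
Conditions: HF·pyridine, pyridine, THF, 0 °C → rt
Reagents that add atoms: none
Why: Buffered fluoride desilylation frees the C14 alcohol under mildly acidic conditions that do not cleave the enol ester, epimerise C5 or trigger aldol reaction of the 1,4‑diketone.

## Compound list

1 | 5‑bromo‑2‑methylpent‑2‑ene | CC(C)=CCCBr | starting material
2 | propyne | CC#C | starting material
3 | (4‑methylpent‑3‑en‑1‑yl)magnesium bromide | CC(C)=CCC[Mg]Br | intermediate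
4 | (4‑methylpent‑3‑en‑1‑yl)copper | CC(C)=CCC[Cu] | intermediate
5 | [(1Z)‑2,6‑dimethylhepta‑1,5‑dien‑1‑yl]copper | [Cu]/C=C(/C)CCC=C(C)C | intermediate
6 | (1Z)‑1‑iodo‑2,6‑dimethylhepta‑1,5‑diene | I/C=C(/C)CCC=C(C)C | intermediate
7 | (3R)‑3‑[(3Z)‑4‑iodo‑3‑methylbut‑3‑en‑1‑yl]‑2,2‑dimethyloxirane | I/C=C(/C)CC[C@H]1OC1(C)C | intermediate
8 | tert‑butyl{[(3R,6Z)‑7‑iodo‑2,6‑dimethylhepta‑1,6‑dien‑3‑yl]oxy}dimethylsilane | I/C=C(/C)CC[C@@H](O[Si](C)(C)C(C)(C)C)C(C)=C | intermediate
9 | (2E)‑3‑methylpent‑2‑en‑4‑yn‑1‑ol | C#C/C(C)=C/CO | starting material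
10 | (2E,4E)‑3‑methyl‑5‑(tributylstannyl)penta‑2,4‑dien‑1‑ol | CCCC[Sn](CCCC)(CCCC)/C=C/C(C)=C/CO | intermediate
11 | {(2S,3S)‑3‑methyl‑3‑[(E)‑2‑(tributylstannyl)ethenyl]oxiran‑2‑yl}methanol | OC[C@@H]1O[C@@]1(C)/C=C/[Sn](CCCC)(CCCC)CCCC | intermediate
12 | (2R,3S)‑3‑methyl‑3‑[(E)‑2‑(tributylstannyl)ethenyl]oxirane‑2‑carbaldehyde | O=C[C@@H]1O[C@@]1(C)/C=C/[Sn](CCCC)(CCCC)CCCC | intermediate
13 | [(1Z,5R)‑5‑(tert‑butyldimethylsilyloxy)‑2,6‑dimethylhepta‑1,6‑dien‑1‑yl]lithium | [Li]/C=C(/C)CC[C@@H](O[Si](C)(C)C(C)(C)C)C(C)=C | intermediate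
14 | epoxy allylic alcohol (5E,7S,8S,9S,10Z,14R), name as in step 7 | CCCC[Sn](CCCC)(CCCC)/C=C/[C@]1(C)O[C@H]1[C@@H](O)/C=C(/C)CC[C@@H](O[Si](C)(C)C(C)(C)C)C(C)=C | intermediate
15 | 1,1‑diethoxyethyl ether (mixed orthoester) of 14 at O9 | CCCC[Sn](CCCC)(CCCC)/C=C/[C@]1(C)O[C@H]1[C@@H](OC(C)(OCC)OCC)/C=C(/C)CC[C@@H](O[Si](C)(C)C(C)(C)C)C(C)=C | intermediate
16 | 1‑ethoxyethenyl ether (ketene acetal) of 14 at O9 | CCCC[Sn](CCCC)(CCCC)/C=C/[C@]1(C)O[C@H]1[C@@H](OC(=C)OCC)/C=C(/C)CC[C@@H](O[Si](C)(C)C(C)(C)C)C(C)=C | intermediate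
17 | Claisen ethyl ester (5E,7S,8S,9E,11S,14R), name as in step 8 | CCCC[Sn](CCCC)(CCCC)/C=C/[C@]1(C)O[C@H]1/C=C/[C@](C)(CC(=O)OCC)CC[C@@H](O[Si](C)(C)C(C)(C)C)C(C)=C | intermediate
18 | ethyl (triphenyl‑λ5‑phosphanylidene)acetate | CCOC(=O)C=P(c1ccccc1)(c1ccccc1)c1ccccc1 | starting material
19 | ethyl iodo(triphenyl‑λ5‑phosphanylidene)acetate | CCOC(=O)C(I)=P(c1ccccc1)(c1ccccc1)c1ccccc1 | intermediate
20 | C2 aldehyde corresponding to 17 (7S,8S,11S,14R) | CCCC[Sn](CCCC)(CCCC)/C=C/[C@]1(C)O[C@H]1/C=C/[C@](C)(CC=O)CC[C@@H](O[Si](C)(C)C(C)(C)C)C(C)=C | intermediate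
21 | (2Z)‑α‑iodoenoate (7S,8S,11S,14R; I on C3 cis to C1) | CCCC[Sn](CCCC)(CCCC)/C=C/[C@]1(C)O[C@H]1/C=C/[C@](C)(C/C=C(\I)C(=O)OCC)CC[C@@H](O[Si](C)(C)C(C)(C)C)C(C)=C | intermediate
22 | (2Z)‑2‑iodoallylic alcohol (C18–OH; 7S,8S,11S,14R) | CCCC[Sn](CCCC)(CCCC)/C=C/[C@]1(C)O[C@H]1/C=C/[C@](C)(C/C=C(\I)CO)CC[C@@H](O[Si](C)(C)C(C)(C)C)C(C)=C | intermediate
23 | 3‑methylbut‑2‑enoic acid (senecioic acid) | CC(C)=CC(=O)O | starting material
24 | seco‑ester (7S,8R,11S,14R), name as in step 12 | CCCC[Sn](CCCC)(CCCC)/C=C/[C@](C)(O)[C@H](OC(=O)C=C(C)C)/C=C/[C@](C)(C/C=C(\I)CO)CC[C@@H](O[Si](C)(C)C(C)(C)C)C(C)=C | intermediate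
25 | 11‑membered dienone (2Z,5E,9E,7S,8R,11S,14R): 7‑OH, 8‑O‑senecioyl, 4‑oxo, 18‑OH, 14‑OTBS | C[C@]1(CC[C@@H](O[Si](C)(C)C(C)(C)C)C(C)=C)C/C=C(/CO)C(=O)/C=C/[C@](C)(O)[C@H](OC(=O)C=C(C)C)/C=C/1 | intermediate
26 | cycloheptenone C6=C7 enol (methyl trans to C5) formed by the oxy‑Cope shift | C=C(C)[C@H](O[Si](C)(C)C(C)(C)C)CC[C@@]1(C)CC=C(CO)C(=O)[C@@H](/C=C(/C)O)[C@@H]1/C=C/OC(=O)C=C(C)C | intermediate
27 | 14‑O‑TBS ether of the target (5S,10S,11S,14R,8E) | C=C(C)[C@H](O[Si](C)(C)C(C)(C)C)CC[C@@]1(C)CC=C(CO)C(=O)[C@@H](CC(C)=O)[C@@H]1/C=C/OC(=O)C=C(C)C | intermediate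
28 | CNP0257974.1 | C=C(C)[C@H](O)CC[C@@]1(C)CC=C(CO)C(=O)[C@@H](CC(C)=O)[C@@H]1/C=C/OC(=O)C=C(C)C | target

## Step count and risks

Total step count: 14.
Longest linear sequence: 10 (steps 1, 2, 3, 7, 8, 10, 11, 12, 13, 14).

**Step 13 (CO macrocyclisation and oxy‑Cope contraction).** Possible failures:
- attack of the C18–OH on the acylpalladium to give a β‑lactone;
- coupling without CO;
- oligomerisation;
- ionisation of the allylic senecioate by zerovalent palladium.

Fallback: close the ring at C5=C6 by metathesis instead. Starting from 24, protodestannylation (HCl in Et2O, CH2Cl2, −40 °C) gives the terminal vinyl carbinol F1. An intermolecular carbonylative Stille coupling with tributyl(vinyl)stannane (CO, Pd2(dba)3, AsPh3, THF, 45 °C) gives the acyclic vinyl ketone F2. Ring‑closing metathesis with the second‑generation Hoveyda–Grubbs catalyst (toluene, 1 mM, 60 °C) comes back to the route at 25, which is then isolated and heated on its own to give 27.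

**Step 12 (carboxylate opening of the trisubstituted divinyl epoxide).** Possible failures are low nucleophilicity of the senecioate and attack at C7 or C10.

Fallback: reverse the polarity of the ester‑forming event.
- Starting from 22, the smaller formate (HCO2Cs, DMF, 50 °C) opens C8 with the same inversion to give the C8 formate F3.
- F3 is methanolysed in the same flask (NaHCO3, MeOH) to the 7,8,18‑triol F4.
- The primary C18–OH is capped (Et3SiCl, imidazole, −20 °C) to give the mono‑TES ether F5.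
- The secondary C8–OH, not the tertiary C7–OH, is acylated with 23 (EDC·HCl, DMAP) to give the TES‑protected seco‑ester F6.
- PPTS in MeOH removes the TES group and comes back to the route at 24.

**Step 7 (facial selectivity at C9).** The possible failure is a poor anti/syn ratio.

Fallback: set C9 by reduction instead of by addition. Starting from 8 and 12, the unselective adduct, which is 14 together with the C9 epimer F7, is oxidised (Dess–Martin periodinane, NaHCO3, CH2Cl2) to the epoxy enone F8. Zn(BH4)2 (Et2O, −30 °C) then delivers hydride to the epoxide‑oxygen face of the s‑cis epoxy ketone. This is the usual anti (erythro) outcome for α,β‑epoxy ketones, and it comes back to the route at 14.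

## Further compounds

F1 | step 13 | destannylated seco‑ester with terminal C5=C6 vinyl carbinol (7S,8R,11S,14R) | C=C[C@](C)(O)[C@H](OC(=O)C=C(C)C)/C=C/[C@](C)(C/C=C(\I)CO)CC[C@@H](O[Si](C)(C)C(C)(C)C)C(C)=C
F2 | step 13 | acyclic vinyl ketone, C3–C4(=O)–CH=CH2, (2Z,7S,8R,11S,14R) | C=C[C@](C)(O)[C@H](OC(=O)C=C(C)C)/C=C/[C@](C)(C/C=C(/CO)C(=O)C=C)CC[C@@H](O[Si](C)(C)C(C)(C)C)C(C)=C
F3 | step 12 | C8 formate of the opened epoxide (7S,8R,11S,14R) | CCCC[Sn](CCCC)(CCCC)/C=C/[C@](C)(O)[C@H](OC=O)/C=C/[C@](C)(C/C=C(\I)CO)CC[C@@H](O[Si](C)(C)C(C)(C)C)C(C)=C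
F4 | step 12 | 7,8,18‑triol (7S,8R,11S,14R) | CCCC[Sn](CCCC)(CCCC)/C=C/[C@](C)(O)[C@H](O)/C=C/[C@](C)(C/C=C(\I)CO)CC[C@@H](O[Si](C)(C)C(C)(C)C)C(C)=C
F5 | step 12 | 18‑O‑TES ether of the triol | CCCC[Sn](CCCC)(CCCC)/C=C/[C@](C)(O)[C@H](O)/C=C/[C@](C)(C/C=C(\I)CO[Si](CC)(CC)CC)CC[C@@H](O[Si](C)(C)C(C)(C)C)C(C)=C
F6 | step 12 | 18‑O‑TES ether of seco‑ester 24 | CCCC[Sn](CCCC)(CCCC)/C=C/[C@](C)(O)[C@H](OC(=O)C=C(C)C)/C=C/[C@](C)(C/C=C(\I)CO[Si](CC)(CC)CC)CC[C@@H](O[Si](C)(C)C(C)(C)C)C(C)=C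
F7 | step 7 | (9R) epimer of 14 | CCCC[Sn](CCCC)(CCCC)/C=C/[C@]1(C)O[C@H]1[C@H](O)/C=C(/C)CC[C@@H](O[Si](C)(C)C(C)(C)C)C(C)=C
F8 | step 7 | C9 epoxy enone (7S,8R,10Z,14R) | CCCC[Sn](CCCC)(CCCC)/C=C/[C@]1(C)O[C@H]1C(=O)/C=C(/C)CC[C@@H](O[Si](C)(C)C(C)(C)C)C(C)=C
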